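Two questions stood before the flasks grey, green and teal: what one molecule does at the fork, and how far J gets in the time.

| flask | J | E | remark | time |
|---|---|---|---|---|
| north-east | 0.030 M | 0.020 M | run made earlier |  |
| west | 0.010 M | 0.020 M | run made earlier |  |
| grey | 0.020 M | 0.0200 M |  | 30 h |
| green | 0.020 M | 0.0600 M |  | 30 h |
| teal | 0.020 M | 0.0800 M |  | 30 h |

| run | time / h | Z / % | G / % | J / % |
|---|---|---|---|---|
| north-east | 2.00 | 6.2 | 0.3 | 93.9 |
| north-east | 4.00 | 11.6 | 0.3 | 87.4 |
| north-east | 5.00 | 13.8 | 0.2 | 84.8 |
| north-east | 8.00 | 20.9 | 0 | 79.6 |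
| north-east | 10.0 | 23.2 | 0.2 | 74.6 |
| west | 2.00 | 7.3 | 0.1 | 93.6 |
| west | 4.00 | 12.2 | 0 | 86.9 |
| west | 5.00 | 15.6 | 0.1 | 84.6 |
| west | 8.00 | 22.8 | 0.3 | 76.4 |
| west | 10.0 | 27.3 | 0.8 | 72.4 |

(scatter of a reading: 0.5 percentage points)
- what was read earlier has a scatter of 0.5 percentage points, one standard deviation
- steps thought possible: J + E <-> Q + Z; G + E -> L; Z + E <-> Q + G
- no earlier run changes the charge of E; that part of a forecast is a guess
- amount of Z at the end, in percent of the J charged, for each flask in turn (grey, green, teal)

I took the fork first, following one complex along its path. J + E makes Z and Z + E spends it, so I assumed that [E] stands in both rates and cancels from the chance at the fork, though no earlier run varies E. That leaves one number, the selectivity factor s, the rate constant of Z + E over that of J + E. Early on, G doubled over the square of Z, both as fractions of the J charged, gives s, and the last readings of both runs, averaged, gave 0.157, a rough reading, with G at 0.2% and 0.8% against a scatter of 0.5 percentage points. With the back steps neglected, I reckoned that Z stops rising where [Z]/[J] reaches 6.38, and this value of [Z]/[J], where making and spending of Z balance, is the turning ratio. On the same reckoning, I put the peak of Z at 70.8% of the J charged.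

How far J gets came from the west run, which, taken as second order, gave 1.74 L mol⁻¹ h⁻¹. So I expected J left at 48.9%, 8.57% and 3.28% in grey, green and teal. Along the path that s sets, these give Z at 48.1%, 70.5% and 65.5%. Grey stays under the turn, while green and teal pass it, so I put teal lower than green.

The forecast gave 49%, 80% and 77%, noting that “the high-E flasks are the less certain”. Its green and teal values stand higher than my peak.

The flasks gave 46.5%, 63.7% and 57.4%.

J + E ⇌ Q + Z (K = 21.0, k = 0.0300 L mol⁻¹ min⁻¹); G + E → L (k = 0.00480 L mol⁻¹ min⁻¹); Z + E ⇌ Q + G (K = 39.0, k = 0.00640 L mol⁻¹ min⁻¹) In grey, [Z]/[J] ended at 0.943, lower than the turning ratio of 6.38, and Z was still being made 4.71 times faster than it was used up, each step taken net. In teal, the ratio was 3.87 after 15.0 h, lower than the turn, and 11.9 after 30.0 h, higher than it, while Z went from 65.1% to 57.4%.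

The numbers in the tables stem from a simulated flask on assumed constants; the scatter is artificial.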